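Ring B is disconnected at C7=C8 together with the isopropenyl alkene C11=C12. A ring-closing enyne metathesis of a ring-A 1,7-enyne closes the six-membered ring B and creates the conjugated C8=C7–C11=C12 diene in a single atom-conserving isomerisation. It exploits the fact that the C7 isopropenyl group stands next to the C8 carbinol, so that this diene is the latent form of both. The precursor is a ring-A cyclohexane carrying the C3 silyl ether, the C4 and C5 methyl groups, a but-2-ynyl group on quaternary C5 and a silyl-protected vinyl carbinol (C9) on C10; it is assembled from a γ-silyloxy enone by cuprate addition and enolate propargylation.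

Key step: step 12

Remarks: TBS = tert-butyldimethylsilyl. Ring A is C1–C2–C3–C4–C5–C10, ring B is C5–C6–C7–C8–C9–C10, and C11–C13 sit on C7. α is the face opposite to the C5 methyl. Bicyclic compounds are named as eremophilanes (trans-decalin, methyl groups on C4 and C5, C11–C13 on C7). CIP letters at C5, C8 and C9 change along the route only because substituent priorities change.

Assumption: enone ketal 1 is bought; if it has to be made, dehydrogenation of 1,4-dioxaspiro[4.5]decan-8-one with 2-iodoxybenzoic acid adds one step.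

Step 1
Reactants: 1 1,4-dioxaspiro[4.5]dec-6-en-8-one
Product: 2 (8R)-1,4-dioxaspiro[4.5]dec-6-en-8-ol
Conditions: RuCl[(R,R)-TsDPEN](p-cymene) (1 mol %), HCO2Na, Bu4NCl (cat.), CH2Cl2/H2O, rt
Reagents that add atoms: none
Why: Asymmetric transfer hydrogenation of the Noyori–Ikariya type reduces the enone carbonyl 1,2 under biphasic formate conditions, and the (R,R)-diamine complex is expected, with the alkene in the role that the aryl group plays in aryl ketones, to give the 8R carbinol that becomes C3 (the mirror-image complex is used should the sense prove opposite).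

Step 2
Reactants: 2 (8R)-1,4-dioxaspiro[4.5]dec-6-en-8-ol
Product: 3 (8R)-8-(TBSO)-1,4-dioxaspiro[4.5]dec-6-ene
Conditions: TBSCl, imidazole, DMF, rt
Reagents that add atoms: tert-butyldimethylsilyl chloride, CC(C)(C)[Si](C)(C)Cl
Why: Standard silylation of a secondary allylic alcohol installs the bulky ether that later steers the cuprate.

Step 3
Reactants: 3 (8R)-8-(TBSO)-1,4-dioxaspiro[4.5]dec-6-ene
Product: 4 (4R)-4-(TBSO)cyclohex-2-en-1-one
Conditions: PPTS (cat.), acetone/H2O, 40 °C
Reagents that add atoms: water, O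
Why: Mild acid-catalysed hydrolysis of the allylic ketal (alkene-stabilised oxocarbenium ion) unmasks the transposed enone without cleaving the secondary silyl ether or touching the stereocentre.

Step 4
Reactants: 4 (4R)-4-(TBSO)cyclohex-2-en-1-one
Product: 5 (4R)-2-iodo-4-(TBSO)cyclohex-2-en-1-one
Conditions: I2, pyridine, CH2Cl2, 0 °C to rt
Reagents that add atoms: iodine, II
Why: α-Iodination of an enone (conjugate addition of pyridine, iodination of the enolate, elimination) places iodine on C2 under conditions too weakly basic to eliminate the γ-silyloxy group.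

Step 5
Reactants: 5 (4R)-2-iodo-4-(TBSO)cyclohex-2-en-1-one
Product: 6 (4R)-2-methyl-4-(TBSO)cyclohex-2-en-1-one
Conditions: Me4Sn, Pd2(dba)3 (cat.), AsPh3, CuI (copper iodide, cat.), NMP, 60 °C
Reagents that add atoms: tetramethylstannane, C[Sn](C)(C)C
Why: Stille coupling (zerovalent palladium inserts into the vinyl C–I bond, Me4Sn transfers methyl) works under neutral conditions that protect the base-sensitive γ-silyloxy enone.

Step 6
Reactants: 6 (4R)-2-methyl-4-(TBSO)cyclohex-2-en-1-one; 7 1-bromobut-2-yne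
Product: 9 (2R,3R,4R)-2-(but-2-yn-1-yl)-2,3-dimethyl-4-(TBSO)cyclohexan-1-one, via lithium enolate 8 (not isolated)
Conditions: Me2CuLi (from MeLi and CuI, copper iodide), Et2O, −78 to −30 °C; then 7, DMPU, THF, −30 to 0 °C
Reagents that add atoms: lithium dimethylcuprate, [Li+].C[Cu-]C
Why: Conjugate addition of the cuprate should occur anti to the γ-silyloxy group (sets C4 trans to the C3 oxygen), and the regiodefined C5 enolate should be alkylated by the propargylic bromide anti to the new C4 methyl, which allylic strain with the C5 methyl holds pseudoaxial, giving the cis-vicinal dimethyl pattern and the quaternary C5.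

Step 7
Reactants: 9 (2R,3R,4R)-2-(but-2-yn-1-yl)-2,3-dimethyl-4-(TBSO)cyclohexan-1-one
Product: 10 (2R,3R,4R)-2-(but-2-yn-1-yl)-2,3-dimethyl-1-methylidene-4-(TBSO)cyclohexane
Conditions: Ph3PCH3Br, KOtBu, toluene, 80 °C
Reagents that add atoms: methyltriphenylphosphonium bromide, C[P+](c1ccccc1)(c1ccccc1)c1ccccc1.[Br-]
Why: Wittig methylenation of the hindered ketone, which has no epimerisable α-stereocentre (C5 is quaternary), introduces C9 as an exocyclic methylene.

Step 8
Reactants: 10 (2R,3R,4R)-2-(but-2-yn-1-yl)-2,3-dimethyl-1-methylidene-4-(TBSO)cyclohexane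
Product: 12 [(1R,2S,3R,4R)-2-(but-2-yn-1-yl)-2,3-dimethyl-4-(TBSO)cyclohexyl]methanol, via B-alkyl-9-BBN adduct 11 (not isolated)
Conditions: 9-BBN, THF, 0 °C to rt; then NaOH, H2O2, 0 °C to rt
Reagents that add atoms: 9-borabicyclo[3.3.1]nonane, B1C2CCCC1CCC2 (boron carried in 11 only); hydrogen peroxide, OO
Why: Anti-Markovnikov hydroboration–oxidation with bulky 9-BBN should prefer the 1,1-disubstituted alkene over the methyl-capped internal alkyne and deliver hydrogen to C10 on the axial α face, anti to the axial C5 methyl on the neighbouring carbon, so that the CH2OH arm becomes equatorial and trans to the butynyl group.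

Step 9
Reactants: 12 [(1R,2S,3R,4R)-2-(but-2-yn-1-yl)-2,3-dimethyl-4-(TBSO)cyclohexyl]methanol
Product: 13 (1R,2R,3R,4R)-2-(but-2-yn-1-yl)-2,3-dimethyl-4-(TBSO)cyclohexane-1-carbaldehyde
Conditions: Dess–Martin periodinane, NaHCO3, CH2Cl2, 0 °C to rt
Reagents that add atoms: none
Why: Buffered Dess–Martin oxidation gives the α-branched aldehyde without epimerising C10, and the aldehyde is used directly.

Step 10
Reactants: 13 (1R,2R,3R,4R)-2-(but-2-yn-1-yl)-2,3-dimethyl-4-(TBSO)cyclohexane-1-carbaldehyde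
Product: 14 (1R)-1-[(1R,2R,3R,4R)-2-(but-2-yn-1-yl)-2,3-dimethyl-4-(TBSO)cyclohexyl]prop-2-en-1-ol
Conditions: CH2=CHMgBr, THF, −78 °C; then H2O
Reagents that add atoms: vinylmagnesium bromide, C=C[Mg]Br
Why: Felkin–Anh addition of the Grignard reagent, with the quaternary C5 as the large group anti to the nucleophile and attack past the C10 hydrogen, should give mainly the carbinol that carries the 9α oxygen of the target, the minor epimer being removed by chromatography.

Step 11
Reactants: 14 (1R)-1-[(1R,2R,3R,4R)-2-(but-2-yn-1-yl)-2,3-dimethyl-4-(TBSO)cyclohexyl]prop-2-en-1-ol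
Product: 15 (1R,2R,3R,4R)-2-(but-2-yn-1-yl)-2,3-dimethyl-4-(TBSO)-1-[(1R)-1-(TBSO)prop-2-en-1-yl]cyclohexane (ring-A enyne)
Conditions: TBSOTf, 2,6-lutidine, CH2Cl2, −78 to 0 °C
Reagents that add atoms: tert-butyldimethylsilyl trifluoromethanesulfonate, CC(C)(C)[Si](C)(C)OS(=O)(=O)C(F)(F)F
Why: Silyl triflate silylation of the hindered allylic alcohol prevents its isomerisation by ruthenium hydride species during the metathesis.

Step 12
Reactants: 15 (1R,2R,3R,4R)-2-(but-2-yn-1-yl)-2,3-dimethyl-4-(TBSO)-1-[(1R)-1-(TBSO)prop-2-en-1-yl]cyclohexane (ring-A enyne)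
Product: 16 (3R,4R,5R,9R,10R)-3,9-bis(TBSO)eremophila-7,11-diene (ring-B diene)
Conditions: second-generation Grubbs catalyst RuCl2(=CHPh)(PCy3)(H2IMes) (5 mol %), ethene (1 atm), toluene (0.005 M), 80 °C
Reagents that add atoms: none
Why: Enyne metathesis: the ruthenium carbene, as [Ru]=CH2 or after loading onto the C8=C12 vinyl group, adds across the C7≡C11 triple bond to a ruthenacyclobutene that opens to a vinylcarbene, and ring closure followed by methylene transfer releases the diene, so the net change is an isomerisation. The closest known reaction type is the ruthenium-carbene ring-closing enyne metathesis of 1,7-enynes bearing methyl-capped alkynes under ethene. Ring B closes in the exo mode with respect to the alkyne (C8 bonds to C7, six-membered), which leaves C11 outside the ring as the isopropenyl carbon. No stereocentre is created, and C3, C4, C5, C9 and C10 are not epimerisable under these neutral conditions. The selectivity needed is exo (six-membered) over endo (seven-membered, C8–C11) closure and cyclisation over oligomerisation. It is secured by the 1,7-spacing, by the quaternary C5 and the equatorial C10 arm holding the two partners gauche to each other, and by high dilution under ethene, which keeps the catalyst as the methylidene.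

Step 13
Reactants: 16 (3R,4R,5R,9R,10R)-3,9-bis(TBSO)eremophila-7,11-diene
Product: 17 (3R,4R,5R,9R,10R)-eremophila-7,11-diene-3,9-diol
Conditions: Bu4NF, THF, rt to 45 °C
Reagents that add atoms: none
Why: Fluoride cleaves both silyl ethers and frees the C9 hydroxyl that is needed to direct the epoxidation.

Step 14
Reactants: 17 (3R,4R,5R,9R,10R)-eremophila-7,11-diene-3,9-diol
Product: 18 (3R,4R,5R,7S,8S,9S,10R)-7,8-epoxyeremophil-11-ene-3,9-diol (7α,8α-epoxide)
Conditions: VO(acac)2 (5 mol %), tBuOOH, CH2Cl2, 0 °C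
Reagents that add atoms: tert-butyl hydroperoxide, CC(C)(C)OO
Why: Vanadium-catalysed hydroxyl-directed epoxidation should react only at the allylic C7=C8 bond and deliver oxygen syn to the 9α hydroxyl, which is also the face anti to the axial C5 methyl, leaving C11=C12 untouched.

Step 15
Reactants: 18 (3R,4R,5R,7S,8S,9S,10R)-7,8-epoxyeremophil-11-ene-3,9-diol
Product: 19 (3R,4R,5R,7S,8R,9S,10R)-eremophil-11-ene-3,8,9-triol
Conditions: Pd2(dba)3·CHCl3 (2.5 mol %), Bu3P (5 mol %), HCO2H, Et3N, 1,4-dioxane, rt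
Reagents that add atoms: none
Why: In this palladium–formate hydrogenolysis of an alkenyl oxirane, zerovalent palladium opens the allylic C7–O bond with inversion to a C7–C11–C12 allyl complex on the β face and hydride is transferred from the metal to the more substituted terminus C7, so H7 should end β, the isopropenyl group α (equatorial) and the 8α hydroxyl is kept.

Step 16
Reactants: 19 (3R,4R,5R,7S,8R,9S,10R)-eremophil-11-ene-3,8,9-triol
Product: 20 (3R,4R,5R,7S,8R,9S,10R)-8,9-(isopropylidenedioxy)eremophil-11-en-3-ol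
Conditions: 2,2-dimethoxypropane, PPTS (cat.), acetone, rt; MeOH quench
Reagents that add atoms: 2,2-dimethoxypropane, COC(C)(C)OC
Why: Acetonide formation is selective for the cis-8,9-diol (five-membered dioxolane) and leaves the isolated C3 hydroxyl free for acylation.

Step 17
Reactants: 21 (3S)-pent-1-yn-3-ol
Product: 23 (4S)-4-hydroxyhex-2-ynoic acid, via dilithio alkoxide acetylide 22 (not isolated)
Conditions: nBuLi (2.1 equiv), THF, −78 °C; CO2, −78 °C to rt; aq. HCl
Reagents that add atoms: n-butyllithium, [Li]CCCC (lithium carried in 22 only); carbon dioxide, O=C=O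
Why: Double deprotonation gives the alkoxide–acetylide, whose carbon terminus is carboxylated by CO2 (acetylide carboxylation) while the carbinol centre is not involved and stays S.

Step 18
Reactants: 24 hex-2-ynoic acid; 23 (4S)-4-hydroxyhex-2-ynoic acid
Product: 26 (4S)-4-(hex-2-ynoyloxy)hex-2-ynoic acid, via hex-2-ynoyl chloride 25 (not isolated)
Conditions: 24, (COCl)2, DMF (cat.), CH2Cl2, 0 °C to rt, evaporation; then 23, CH2Cl2, rt, no base; aq. THF work-up
Reagents that add atoms: oxalyl chloride, O=C(Cl)C(Cl)=O (chlorine carried in 25 only)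
Why: O-Acylation of a hydroxy acid by an acid chloride without base acylates the alcohol, since the weakly nucleophilic ynoic acid group reacts at most reversibly to a mixed anhydride that the aqueous work-up hydrolyses, and the stereocentre is untouched.

Step 19
Reactants: 20 (3R,4R,5R,7S,8R,9S,10R)-8,9-(isopropylidenedioxy)eremophil-11-en-3-ol; 26 (4S)-4-(hex-2-ynoyloxy)hex-2-ynoic acid
Product: 27 (3R,4R,5R,7S,8R,9S,10R)-8,9-(isopropylidenedioxy)eremophil-11-en-3-yl (4S)-4-(hex-2-ynoyloxy)hex-2-ynoate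
Conditions: DCC, DMAP (10 mol %), CH2Cl2, −20 to 0 °C
Reagents that add atoms: none
Why: Steglich esterification acylates the equatorial C3 hydroxyl, and coupling at the ynoate stage avoids the Z-to-E isomerisation that activation of the corresponding (Z)-enoic acid would risk.

Step 20
Reactants: 27 (3R,4R,5R,7S,8R,9S,10R)-8,9-(isopropylidenedioxy)eremophil-11-en-3-yl (4S)-4-(hex-2-ynoyloxy)hex-2-ynoate
Product: 28 (3R,4R,5R,7S,8R,9S,10R)-8,9-(isopropylidenedioxy)eremophil-11-en-3-yl (2Z,4S)-4-[(2Z)-hex-2-enoyloxy]hex-2-enoate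
Conditions: H2 (1 atm), Pd/CaCO3 poisoned with Pb(OAc)2, quinoline, EtOAc, rt
Reagents that add atoms: none
Why: Lindlar semihydrogenation adds one equivalent of H2 syn to each ynoate to give the two (Z)-enoates, and the poisoned catalyst should spare the 1,1-disubstituted isopropenyl alkene when the uptake is stopped at two equivalents.

Step 21
Reactants: 28 (3R,4R,5R,7S,8R,9S,10R)-8,9-(isopropylidenedioxy)eremophil-11-en-3-yl (2Z,4S)-4-[(2Z)-hex-2-enoyloxy]hex-2-enoate
Product: 29 (3R,4R,5R,7S,8R,9S,10R)-8,9-dihydroxyeremophil-11-en-3-yl (2Z,4S)-4-[(2Z)-hex-2-enoyloxy]hex-2-enoate (CNP0271544.1)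
Conditions: AcOH/H2O (4:1), 40 °C
Reagents that add atoms: none
Why: Mild aqueous acid hydrolyses the acetonide without touching the esters, the (Z)-alkenes or the isopropenyl group, and releases the target.

Compound list
1 | 1,4-dioxaspiro[4.5]dec-6-en-8-one | O=C1C=CC2(CC1)OCCO2 | starting material
2 | (8R)-1,4-dioxaspiro[4.5]dec-6-en-8-ol | O[C@@H]1CCC2(OCCO2)C=C1 | intermediate
3 | (8R)-8-(TBSO)-1,4-dioxaspiro[4.5]dec-6-ene | CC(C)(C)[Si](C)(C)O[C@@H]1CCC2(OCCO2)C=C1 | intermediate
4 | (4R)-4-(TBSO)cyclohex-2-en-1-one | O=C1CC[C@@H](O[Si](C)(C)C(C)(C)C)C=C1 | intermediate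
5 | (4R)-2-iodo-4-(TBSO)cyclohex-2-en-1-one | O=C1CC[C@@H](O[Si](C)(C)C(C)(C)C)C=C1I | intermediate
6 | (4R)-2-methyl-4-(TBSO)cyclohex-2-en-1-one | O=C1CC[C@@H](O[Si](C)(C)C(C)(C)C)C=C1C | intermediate
7 | 1-bromobut-2-yne | CC#CCBr | starting material
8 | lithium (3R,4R)-2,3-dimethyl-4-(TBSO)cyclohex-1-en-1-olate | [Li]OC1=C(C)[C@@H](C)[C@H](O[Si](C)(C)C(C)(C)C)CC1 | intermediate
9 | (2R,3R,4R)-2-(but-2-yn-1-yl)-2,3-dimethyl-4-(TBSO)cyclohexan-1-one | CC#CC[C@]1(C)[C@@H](C)[C@H](O[Si](C)(C)C(C)(C)C)CCC1=O | intermediate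
10 | (2R,3R,4R)-2-(but-2-yn-1-yl)-2,3-dimethyl-1-methylidene-4-(TBSO)cyclohexane | CC#CC[C@]1(C)[C@@H](C)[C@H](O[Si](C)(C)C(C)(C)C)CCC1=C | intermediate
11 | 9-{[(1R,2S,3R,4R)-2-(but-2-yn-1-yl)-2,3-dimethyl-4-(TBSO)cyclohexyl]methyl}-9-borabicyclo[3.3.1]nonane | CC#CC[C@]1(C)[C@@H](C)[C@H](O[Si](C)(C)C(C)(C)C)CC[C@H]1CB1C2CCCC1CCC2 | intermediate
12 | [(1R,2S,3R,4R)-2-(but-2-yn-1-yl)-2,3-dimethyl-4-(TBSO)cyclohexyl]methanol | CC#CC[C@]1(C)[C@@H](C)[C@H](O[Si](C)(C)C(C)(C)C)CC[C@H]1CO | intermediate
13 | (1R,2R,3R,4R)-2-(but-2-yn-1-yl)-2,3-dimethyl-4-(TBSO)cyclohexane-1-carbaldehyde | CC#CC[C@]1(C)[C@@H](C)[C@H](O[Si](C)(C)C(C)(C)C)CC[C@H]1C=O | intermediate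
14 | (1R)-1-[(1R,2R,3R,4R)-2-(but-2-yn-1-yl)-2,3-dimethyl-4-(TBSO)cyclohexyl]prop-2-en-1-ol | CC#CC[C@]1(C)[C@@H](C)[C@H](O[Si](C)(C)C(C)(C)C)CC[C@H]1[C@H](O)C=C | intermediate
15 | (1R,2R,3R,4R)-2-(but-2-yn-1-yl)-2,3-dimethyl-4-(TBSO)-1-[(1R)-1-(TBSO)prop-2-en-1-yl]cyclohexane (ring-A enyne) | CC#CC[C@]1(C)[C@@H](C)[C@H](O[Si](C)(C)C(C)(C)C)CC[C@H]1[C@H](O[Si](C)(C)C(C)(C)C)C=C | intermediate
16 | (3R,4R,5R,9R,10R)-3,9-bis(TBSO)eremophila-7,11-diene (ring-B diene) | C=C(C)C=1C[C@]2(C)[C@@H](C)[C@H](O[Si](C)(C)C(C)(C)C)CC[C@H]2[C@H](O[Si](C)(C)C(C)(C)C)C=1 | intermediate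
17 | (3R,4R,5R,9R,10R)-eremophila-7,11-diene-3,9-diol | C=C(C)C=1C[C@]2(C)[C@@H](C)[C@H](O)CC[C@H]2[C@H](O)C=1 | intermediate
18 | (3R,4R,5R,7S,8S,9S,10R)-7,8-epoxyeremophil-11-ene-3,9-diol (7α,8α-epoxide) | C=C(C)[C@@]12C[C@]3(C)[C@@H](C)[C@H](O)CC[C@H]3[C@H](O)[C@@H]1O2 | intermediate
19 | (3R,4R,5R,7S,8R,9S,10R)-eremophil-11-ene-3,8,9-triol | C=C(C)[C@@H]1C[C@]2(C)[C@@H](C)[C@H](O)CC[C@H]2[C@H](O)[C@@H]1O | intermediate
20 | (3R,4R,5R,7S,8R,9S,10R)-8,9-(isopropylidenedioxy)eremophil-11-en-3-ol | C=C(C)[C@@H]1C[C@]2(C)[C@@H](C)[C@H](O)CC[C@H]2[C@@H]3OC(C)(C)O[C@H]13 | intermediate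
21 | (3S)-pent-1-yn-3-ol | C#C[C@H](CC)O | starting material
22 | dilithium (3S)-pent-1-yn-1-id-3-olate | [Li]C#C[C@H](CC)O[Li] | intermediate
23 | (4S)-4-hydroxyhex-2-ynoic acid | OC(=O)C#C[C@H](CC)O | intermediate
24 | hex-2-ynoic acid | CCCC#CC(O)=O | starting material
25 | hex-2-ynoyl chloride | CCCC#CC(Cl)=O | intermediate
26 | (4S)-4-(hex-2-ynoyloxy)hex-2-ynoic acid | OC(=O)C#C[C@H](CC)OC(=O)C#CCCC | intermediate
27 | (3R,4R,5R,7S,8R,9S,10R)-8,9-(isopropylidenedioxy)eremophil-11-en-3-yl (4S)-4-(hex-2-ynoyloxy)hex-2-ynoate | C=C(C)[C@@H]1C[C@]2(C)[C@@H](C)[C@H](OC(=O)C#C[C@H](CC)OC(=O)C#CCCC)CC[C@H]2[C@@H]3OC(C)(C)O[C@H]13 | intermediate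
28 | (3R,4R,5R,7S,8R,9S,10R)-8,9-(isopropylidenedioxy)eremophil-11-en-3-yl (2Z,4S)-4-[(2Z)-hex-2-enoyloxy]hex-2-enoate | C=C(C)[C@@H]1C[C@]2(C)[C@@H](C)[C@H](OC(=O)/C=C\[C@H](CC)OC(=O)/C=C\CCC)CC[C@H]2[C@@H]3OC(C)(C)O[C@H]13 | intermediate
29 | (3R,4R,5R,7S,8R,9S,10R)-8,9-dihydroxyeremophil-11-en-3-yl (2Z,4S)-4-[(2Z)-hex-2-enoyloxy]hex-2-enoate (CNP0271544.1) | C=C(C)[C@@H]1C[C@]2(C)[C@@H](C)[C@H](OC(=O)/C=C\[C@H](CC)OC(=O)/C=C\CCC)CC[C@H]2[C@H](O)[C@@H]1O | target

Total step count: 21. Longest linear sequence: 19 steps (steps 1–16 and 19–21); the side-chain acid takes steps 17 and 18.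

Steps most likely to fail

1. Step 12 (ring-closing enyne metathesis). Loading of the ruthenium carbene onto the hindered vinyl group beside the silyloxy-bearing C9 may be slow, so that endo closure to a seven-membered ring or oligomerisation of the alkyne takes over. Fallback, from 15 back to 16: the two metathesis events are separated. Enyne 15 is first treated with ethene under pressure and the same ruthenium carbene (cross enyne metathesis of the internal alkyne). This should give the 2,3-disubstituted buta-1,3-diene, (1R,2R,3R,4R)-2,3-dimethyl-2-(3-methyl-2-methylidenebut-3-en-1-yl)-4-(TBSO)-1-[(1R)-1-(TBSO)prop-2-en-1-yl]cyclohexane F1. Ring-closing olefin metathesis of this triene between the C8=C12 vinyl group and the C7 methylidene (second-generation Hoveyda–Grubbs catalyst RuCl2(=CH-2-iPrOC6H4)(H2IMes), toluene, 80 °C) then closes ring B with loss of ethene and returns to diene 16.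

2. Step 15 (palladium–formate hydrogenolysis). The allylpalladium intermediate may exchange faces through its unsubstituted C12 terminus before hydride transfer, which would erode the configuration at C7, or it may undergo β-hydride elimination towards a dienol. Fallback, from 18 back to 19: the allyl-metal chemistry is replaced by a Lewis-acid-templated SN2 hydride opening of the 2,3-epoxy alcohol. With LiBH4 and Ti(OiPr)4 (THF/benzene, 0 °C to rt), titanium bound to the C9 alkoxide and the oxirane should direct hydride to C7, the oxirane carbon remote from the carbinol, with inversion. This gives triol 19 directly and no new compound arises (F0).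

3. Step 8 (hydroboration–oxidation). The but-2-ynyl triple bond may compete for the borane, or the facial selectivity at C10 may be insufficient. Fallback, from 9 back to 13: one-carbon homologation through an enol ether. Wittig reaction of ketone 9 with Ph3P=CHOMe (from Ph3P(CH2OMe)Cl and KN(SiMe3)2, THF, 0 °C to rt) should give the methyl enol ether (2R,3R,4R)-2-(but-2-yn-1-yl)-1-(methoxymethylidene)-2,3-dimethyl-4-(TBSO)cyclohexane F2 as an E/Z mixture. Mild hydrolysis (Cl3CCO2H, wet CH2Cl2, 0 °C), with kinetic protonation of C10 on the α face anti to the axial C5 methyl, then gives aldehyde 13. The alkyne never meets a borane, steps 7–9 are replaced by two steps, and the route resumes at step 10.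

Further compounds
F1 | step 12 | (1R,2R,3R,4R)-2,3-dimethyl-2-(3-methyl-2-methylidenebut-3-en-1-yl)-4-(TBSO)-1-[(1R)-1-(TBSO)prop-2-en-1-yl]cyclohexane | C=C(C)C(=C)C[C@]1(C)[C@@H](C)[C@H](O[Si](C)(C)C(C)(C)C)CC[C@H]1[C@H](O[Si](C)(C)C(C)(C)C)C=C
F0 | step 15 | none | none
F2 | step 8 | (2R,3R,4R)-2-(but-2-yn-1-yl)-1-(methoxymethylidene)-2,3-dimethyl-4-(TBSO)cyclohexane (E/Z mixture) | CC#CC[C@]1(C)[C@@H](C)[C@H](O[Si](C)(C)C(C)(C)C)CCC1=COC
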